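**Strategy**

The target is a guaiane, a cyclopentane fused to a cycloheptene (ring fusion C1/C5, C1=C10). The route rests on a formal (4+3) disconnection of the seven-membered ring across C1–C5 and C8–C9. A rhodium vinylcarbene at C1 (C9=C10–C1) cyclopropanates the C5=C6 end of a tethered 2-siloxydiene (C5 to C8), and the cis-divinylcyclopropane undergoes Cope rearrangement: one operation closes both rings and delivers the C1=C10 alkene, flanked by C5–H and C9H2, which is the feature exploited. The precursor is an open-chain sulfonylhydrazone from (S)-linalool whose C4 carbinol is tied to the C6 enol oxygen in a silylene ring; C4 thereby dictates C5, and C6 to C8 follow by substrate control.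

Key step: step 8

Remark: ring atoms carry guaiane numbers (C1/C5 ring fusion, C2–C4 in the five-membered ring, C6–C10 in the seven-membered ring; C4 bears methyl and hydroxyl, C7 the isopropyl, C10 the ring methyl); β is the face of the C4 hydroxyl and α the face of H5; (S)-(+)-linalool of high enantiomeric purity and 2-bromo-3-methylbut-1-ene are taken as purchasable.

**Route**

Step 1
Reactants: 1 (S)-(+)-linalool
Product: 3 (3S)-3,7-dimethyloct-6-ene-1,3-diol, via B-alkyl-9-BBN adduct 2 (not isolated)
Conditions: 9-BBN (2.2 equiv), THF, 0 °C to rt; then NaOH, H2O2, 0 °C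
Reagents that add atoms: hydrogen peroxide, OO
Why: Anti-Markovnikov hydroboration–oxidation, in which 9-BBN should add only to the monosubstituted vinyl group and leave the trisubstituted alkene, the purchased carbinol stereocentre (later C4) not being touched.

Step 2
Reactants: 3 (3S)-3,7-dimethyloct-6-ene-1,3-diol
Product: 4 (3S)-3-hydroxy-3,7-dimethyloct-6-enal
Conditions: TEMPO (10 mol %), PhI(OAc)2, CH2Cl2, rt; used crude
Reagents that add atoms: none
Why: The nitroxyl-catalysed (TEMPO) oxidation is selective for the primary alcohol and stops at the aldehyde, the tertiary alcohol and the alkene being inert under these near-neutral conditions.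

Step 3
Reactants: 4 (3S)-3-hydroxy-3,7-dimethyloct-6-enal; 5 2-bromo-3-methylbut-1-ene
Product: 6 (6S)-2,6,10-trimethyl-3-methylideneundec-9-ene-4,6-diol (both C4 epimers)
Conditions: 5, Mg, THF, rt (Grignard reagent, 2.5 equiv); then 4, THF, −78 to 0 °C; NH4Cl aq
Reagents that add atoms: none
Why: Grignard 1,2-addition to the aldehyde (one equivalent is spent on the tertiary hydroxyl) brings in C7, C8 and the isopropyl group, and the new carbinol centre is erased by the next oxidation.

Step 4
Reactants: 6 (6S)-2,6,10-trimethyl-3-methylideneundec-9-ene-4,6-diol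
Product: 7 (6S)-6-hydroxy-2,6,10-trimethyl-3-methylideneundec-9-en-4-one
Conditions: MnO2 (excess), CH2Cl2, rt
Reagents that add atoms: none
Why: Allylic alcohol oxidation with MnO2 is selective for the secondary allylic carbinol and should give the α-isopropyl vinyl ketone under neutral conditions that avoid retro-aldol cleavage and oxa-Michael closure of the β-hydroxy enone.

Step 5
Reactants: 7 (6S)-6-hydroxy-2,6,10-trimethyl-3-methylideneundec-9-en-4-one
Product: 10 (6S)-6-hydroxy-2,6,10-trimethyl-3-methylideneundec-10-ene-4,9-dione, via allylic hydroperoxide 8 (not isolated), via peroxyacetate 9 (not isolated)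
Conditions: O2, tetraphenylporphyrin (cat.), visible light, CH2Cl2, 0 °C; then Ac2O, pyridine, 0 °C to rt
Reagents that add atoms: dioxygen (as singlet oxygen), O=O
Why: The Schenck ene reaction of singlet oxygen with the only electron-rich alkene gives the secondary allylic hydroperoxide, and acetylation with Kornblum–DeLaMare-type elimination turns it into the isopropenyl ketone; the ene step is not expected to discriminate well between the two allylic positions, and the tertiary regioisomer, which cannot eliminate, is separated here.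

Step 6
Reactants: 10 (6S)-6-hydroxy-2,6,10-trimethyl-3-methylideneundec-10-ene-4,9-dione
Product: 11 (4S)-2,2-di-tert-butyl-4-methyl-6-(3-methylbut-1-en-2-yl)-4-(4-methyl-3-oxopent-4-en-1-yl)-4H-1,3,2-dioxasiline
Conditions: tBu2Si(OTf)2 (1.05 equiv), Et3N, CH2Cl2, −78 to 0 °C
Reagents that add atoms: di-tert-butylsilyl bis(trifluoromethanesulfonate), CC(C)(C)[Si](OS(=O)(=O)C(F)(F)F)(OS(=O)(=O)C(F)(F)F)C(C)(C)C
Why: Silylene formation, in which the bis-triflate silylates the tertiary alcohol and then, by amine-mediated soft enolisation, the oxygen of the β-ketone in a six-membered ring (the other ketone would need a seven-membered ring), should give the C5=C6 enol ether with O6 cis to C4 and hence the 2-siloxydiene.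

Step 7
Reactants: 11 (4S)-2,2-di-tert-butyl-4-methyl-6-(3-methylbut-1-en-2-yl)-4-(4-methyl-3-oxopent-4-en-1-yl)-4H-1,3,2-dioxasiline
Product: 12 2-(trifluoromethyl)benzenesulfonylhydrazone of 11 at the isopropenyl ketone
Conditions: 2-(trifluoromethyl)benzenesulfonohydrazide (1.1 equiv), MgSO4, THF, rt
Reagents that add atoms: 2-(trifluoromethyl)benzenesulfonohydrazide, NNS(=O)(=O)c1ccccc1C(F)(F)F
Why: Hydrazone condensation at the only remaining ketone, under neutral conditions that should spare the hindered cyclic silyl enol ether, installs a diazo precursor that fragments well below room temperature.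

Step 8
Reactants: 12 2-(trifluoromethyl)benzenesulfonylhydrazone of 11
Product: 16 4β,6-O-(di-tert-butylsilylene)-5αH-guaia-1(10),6-diene-4β,6-diol (tricyclic silyl enol ether), via sodium hydrazonide 13 (not isolated), via vinyl diazoalkane 14 (not isolated), via cis-divinylcyclopropane 15 (not isolated)
Conditions: NaH, CH2Cl2, −40 °C; Rh2(OPiv)4 (2 mol %), −40 to 0 °C; then 40 °C
Reagents that add atoms: none
Why: Bamford–Stevens fragmentation of the sulfonylhydrazone anion releases the vinyl diazoalkane, which Rh2(OPiv)4 converts into a rhodium vinylcarbene at C1; this adds to the tethered enol ether C5=C6, and the cis-divinylcyclopropane 15 rearranges by a boat Cope shift that breaks C1–C6 and forms C8–C9. The closest known type is the tandem vinylcarbene cyclopropanation/divinylcyclopropane rearrangement (formal (4+3) cycloaddition), known intramolecularly for hydroazulenes and with vinylcarbenes generated from unsaturated sulfonylhydrazones. The five-membered ring closes in the (2+1) carbene addition through the three-atom tether (a bicyclo[3.1.0]hexane), the seven-membered ring in the (3,3)-sigmatropic step. The only new permanent stereocentre, C5, is set by C4: in the dioxasiline the ring oxygen O4 lies near the enol ether plane, so the carbene tether (C3) and the C4 methyl sit on opposite faces and the carbene can only reach the face that leaves O4 cis to C6, that is H5 α; C1 and C6 of 15 are transient. The cis relation of the two alkenyl groups needed for the Cope step is secured by the ring-enforced enol ether geometry (C7 trans to C4). The step needs cyclopropanation to outrun 1,2-hydride shift from C2 and pyrazole formation, which the five-membered tether, the electron-rich enol ether, the bulky carboxylate ligands and the low temperature should secure, and it needs attack at C5=C6 and not at C7=C8, which the tether length secures.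

Step 9
Reactants: 16 4β,6-O-(di-tert-butylsilylene)-5αH-guaia-1(10),6-diene-4β,6-diol
Product: 18 4β-hydroxy-5αH-guaia-1(10),7-dien-6-one, via acetoxysilyl enone 17 (not isolated)
Conditions: Pd(OAc)2 (1.1 equiv), MeCN, rt; then HF·pyridine, pyridine, THF, 0 °C
Reagents that add atoms: none
Why: Saegusa–Ito oxidation, in which Pd(OAc)2 turns the enol silane into the C7 palladium enolate and β-hydride elimination towards the ring methylene C8 should give the Δ7 enone, after which fluoride frees the tertiary alcohol, the neutral to weakly acidic conditions avoiding enolisation towards C5.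

Step 10
Reactants: 18 4β-hydroxy-5αH-guaia-1(10),7-dien-6-one
Product: 19 5αH-guaia-1(10),7-diene-4β,6β-diol
Conditions: NaBH4, CeCl3·7H2O, MeOH, −78 to −40 °C
Reagents that add atoms: none
Why: Luche reduction gives clean 1,2-reduction, and hydride should add to C6 from the α face (the face of H5) because the cyclopentane ring with its β hydroxyl is folded over the β face of the enone, which sets the 6β-hydroxyl.

Step 11
Reactants: 19 5αH-guaia-1(10),7-diene-4β,6β-diol
Product: 21 5αH,7αH-guai-1(10)-ene-4β,6β,8α-triol, via C8 alkylborane 20 (not isolated)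
Conditions: BH3·SMe2 (3 equiv), THF, 0 °C to rt; then NaOH, H2O2, 0 °C
Reagents that add atoms: hydrogen peroxide, OO
Why: Hydroboration–oxidation, in which borane should add syn across the trisubstituted C7=C8 bond (faster than across the tetrasubstituted C1=C10 bond) with boron at C8 and from the α face anti to the allylic C6 oxygen, so that H7 and the new 8-hydroxyl are both α.

Step 12
Reactants: 21 5αH,7αH-guai-1(10)-ene-4β,6β,8α-triol; 22 4-acetoxybenzoyl chloride
Product: 23 8α-(4-acetoxybenzoyloxy)-5αH,7αH-guai-1(10)-ene-4β,6β-diol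
Conditions: 22 (1.05 equiv), pyridine, DMAP (5 mol %), CH2Cl2, −30 to 0 °C
Reagents that add atoms: none
Why: Site-selective acylation by DMAP-catalysed acyl transfer should take the 8α-hydroxyl, the least hindered alcohol, since the 6β-hydroxyl is flanked by the ring fusion and the cis isopropyl group and the 4-hydroxyl is tertiary.

Step 13
Reactants: 23 8α-(4-acetoxybenzoyloxy)-5αH,7αH-guai-1(10)-ene-4β,6β-diol
Product: 24 8α-(4-hydroxybenzoyloxy)-5αH,7αH-guai-1(10)-ene-4β,6β-diol (4S,5S,6R,7S,8S; the target)
Conditions: K2CO3 (0.2 equiv), MeOH, 0 °C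
Reagents that add atoms: none
Why: Base-catalysed transesterification should remove the aryl acetate, which is far more electrophilic than the hindered secondary alkyl benzoate, and release the phenol at a temperature that disfavours acyl migration to the 6-hydroxyl.

**Compound list**

1 | (S)-(+)-linalool, (3S)-3,7-dimethylocta-1,6-dien-3-ol | C=C[C@@](C)(O)CCC=C(C)C | starting material
2 | 9-[(3R)-3-hydroxy-3,7-dimethyloct-6-en-1-yl]-9-borabicyclo[3.3.1]nonane | B1(CC[C@@](C)(O)CCC=C(C)C)C2CCCC1CCC2 | intermediate (not isolated)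
3 | (3S)-3,7-dimethyloct-6-ene-1,3-diol | OCC[C@@](C)(O)CCC=C(C)C | intermediate
4 | (3S)-3-hydroxy-3,7-dimethyloct-6-enal | O=CC[C@@](C)(O)CCC=C(C)C | intermediate
5 | 2-bromo-3-methylbut-1-ene | CC(C)C(Br)=C | starting material
6 | (6S)-2,6,10-trimethyl-3-methylideneundec-9-ene-4,6-diol (both C4 epimers) | CC(C)C(=C)C(O)C[C@@](C)(O)CCC=C(C)C | intermediate
7 | (6S)-6-hydroxy-2,6,10-trimethyl-3-methylideneundec-9-en-4-one | CC(C)C(=C)C(=O)C[C@@](C)(O)CCC=C(C)C | intermediate
8 | (6S)-9-hydroperoxy-6-hydroxy-2,6,10-trimethyl-3-methylideneundec-10-en-4-one (C9 epimers) | CC(C)C(=C)C(=O)C[C@@](C)(O)CCC(OO)C(C)=C | intermediate (not isolated)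
9 | peroxyacetate of 8 | CC(C)C(=C)C(=O)C[C@@](C)(O)CCC(OOC(C)=O)C(C)=C | intermediate (not isolated)
10 | (6S)-6-hydroxy-2,6,10-trimethyl-3-methylideneundec-10-ene-4,9-dione | CC(C)C(=C)C(=O)C[C@@](C)(O)CCC(=O)C(C)=C | intermediate
11 | (4S)-2,2-di-tert-butyl-4-methyl-6-(3-methylbut-1-en-2-yl)-4-(4-methyl-3-oxopent-4-en-1-yl)-4H-1,3,2-dioxasiline | CC(C)C(=C)C1=C[C@](C)(CCC(=O)C(C)=C)O[Si](C(C)(C)C)(C(C)(C)C)O1 | intermediate
12 | 2-(trifluoromethyl)benzenesulfonylhydrazone of 11 at the isopropenyl ketone | CC(C)C(=C)C1=C[C@](C)(CCC(=NNS(=O)(=O)c2ccccc2C(F)(F)F)C(C)=C)O[Si](C(C)(C)C)(C(C)(C)C)O1 | intermediate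
13 | sodium salt of 12 | CC(C)C(=C)C1=C[C@](C)(CCC(=N[N-]S(=O)(=O)c2ccccc2C(F)(F)F)C(C)=C)O[Si](C(C)(C)C)(C(C)(C)C)O1.[Na+] | intermediate (not isolated)
14 | vinyl diazoalkane (diazo group at C1, isopropenyl attached) | CC(C)C(=C)C1=C[C@](C)(CCC(=[N+]=[N-])C(C)=C)O[Si](C(C)(C)C)(C(C)(C)C)O1 | intermediate (not isolated)
15 | cis-divinylcyclopropane: bicyclo[3.1.0]hexane (cyclopropane C1, C5, C6) fused to the dioxasilinane, isopropenyl on C1 and 3-methylbut-1-en-2-yl on C6 both exo | C=C(C)[C@]12CC[C@]3(C)O[Si](C(C)(C)C)(C(C)(C)C)O[C@@]1(C(=C)C(C)C)[C@H]23 | intermediate (not isolated)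
16 | 4β,6-O-(di-tert-butylsilylene)-5αH-guaia-1(10),6-diene-4β,6-diol | CC1=C2CC[C@]3(C)O[Si](C(C)(C)C)(C(C)(C)C)OC(=C(C(C)C)CC1)[C@H]23 | intermediate
17 | 4β-[acetoxy(di-tert-butyl)silyloxy]-5αH-guaia-1(10),7-dien-6-one | CC1=C2CC[C@](C)(O[Si](OC(C)=O)(C(C)(C)C)C(C)(C)C)[C@@H]2C(=O)C(C(C)C)=CC1 | intermediate (not isolated)
18 | 4β-hydroxy-5αH-guaia-1(10),7-dien-6-one | CC1=C2CC[C@](C)(O)[C@@H]2C(=O)C(C(C)C)=CC1 | intermediate
19 | 5αH-guaia-1(10),7-diene-4β,6β-diol | CC1=C2CC[C@](C)(O)[C@@H]2[C@H](O)C(C(C)C)=CC1 | intermediate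
20 | 8α-boryl-5αH,7αH-guai-1(10)-ene-4β,6β-diol (hydroxyls carried as borates in the flask, drawn free) | CC1=C2CC[C@](C)(O)[C@@H]2[C@H](O)[C@H](C(C)C)[C@@H](B)C1 | intermediate (not isolated)
21 | 5αH,7αH-guai-1(10)-ene-4β,6β,8α-triol | CC1=C2CC[C@](C)(O)[C@@H]2[C@H](O)[C@H](C(C)C)[C@@H](O)C1 | intermediate
22 | 4-acetoxybenzoyl chloride | CC(=O)Oc1ccc(cc1)C(Cl)=O | starting material
23 | 8α-(4-acetoxybenzoyloxy)-5αH,7αH-guai-1(10)-ene-4β,6β-diol | CC1=C2CC[C@](C)(O)[C@@H]2[C@H](O)[C@H](C(C)C)[C@@H](OC(=O)c2ccc(OC(C)=O)cc2)C1 | intermediate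
24 | 8α-(4-hydroxybenzoyloxy)-5αH,7αH-guai-1(10)-ene-4β,6β-diol, (4S,5S,6R,7S,8S) | CC1=C2CC[C@](C)(O)[C@@H]2[C@H](O)[C@H](C(C)C)[C@@H](OC(=O)c2ccc(O)cc2)C1 | target

**Step count and risks**

Total steps: 13. Longest linear sequence: 13 steps (1 to 24).

Steps most likely to fail:

Step 8. The carbene may be lost to 1,2-hydride migration from C2, or the vinyl diazoalkane may close to a pyrazole before rhodium captures it. The fallback makes the same two bonds by a cationic (4+3) cycloaddition; it sets out from 11 and returns at 16. Luche reduction of the isopropenyl ketone of 11 should give the allylic alcohol (4S)-2,2-di-tert-butyl-4-(3-hydroxy-4-methylpent-4-en-1-yl)-4-methyl-6-(3-methylbut-1-en-2-yl)-4H-1,3,2-dioxasiline F1. Its triflate, formed with Tf2O and 2,6-lutidine in CH2Cl2 at −78 °C, should ionise to the 2-methylallyl cation. The enol ether carbon C5 traps this cation at C1, and the resulting silyloxy-stabilised cation is trapped at C8 by the isopropenyl methylene C9. Loss of H1 from the tertiary C10 cation would then deliver 16, the silylene ring again fixing C5 relative to C4.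

Step 9. Transmetalation from the hindered silicon may be slow, β-hydride elimination may run towards the isopropyl methine (exocyclic enone), and the β,γ-unsaturated ketone may lose C5 configuration by enolisation. The fallback sets out from 16 and returns at 18. HF·pyridine in THF at 0 °C should cleave the silylene with protonation at C7 to give the hydroxy ketone 4β-hydroxy-5αH-guai-1(10)-en-6-one F2 (C7 epimers). IBX in DMSO at 70 °C should then dehydrogenate the free ketone by single-electron transfer; only the C7–C8 side can react, since C5 has no hydrogen-bearing β carbon, which leads to 18.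

Step 12. Acylation may not discriminate enough between the 8α- and 6β-hydroxyls, and the free hydroxyls may also erode facial control in step 11. The fallback sets out from 19 and returns at 23. tBu2Si(OTf)2 and 2,6-lutidine should tie the cis 4β,6β-diol of 19 into the silylene 4β,6β-O-(di-tert-butylsilylene)-5αH-guaia-1(10),7-diene-4β,6β-diol F3, whose β face is now shielded. Hydroboration–oxidation (BH3·SMe2, then NaOH, H2O2) should give the single free alcohol 4β,6β-O-(di-tert-butylsilylene)-5αH,7αH-guai-1(10)-ene-4β,6β,8α-triol F4. Acylation with 22 (pyridine, DMAP) gives the ester 8α-(4-acetoxybenzoyloxy) silylene F5, and HF·pyridine removes the silylene to give 23.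

Further compounds
F1 | step 8 | (4S)-2,2-di-tert-butyl-4-(3-hydroxy-4-methylpent-4-en-1-yl)-4-methyl-6-(3-methylbut-1-en-2-yl)-4H-1,3,2-dioxasiline (carbinol epimers) | CC(C)C(=C)C1=C[C@](C)(CCC(O)C(C)=C)O[Si](C(C)(C)C)(C(C)(C)C)O1
F2 | step 9 | 4β-hydroxy-5αH-guai-1(10)-en-6-one (C7 epimers) | CC1=C2CC[C@](C)(O)[C@@H]2C(=O)C(C(C)C)CC1
F3 | step 12 | 4β,6β-O-(di-tert-butylsilylene)-5αH-guaia-1(10),7-diene-4β,6β-diol | CC1=C2CC[C@]3(C)O[Si](C(C)(C)C)(C(C)(C)C)O[C@H](C(C(C)C)=CC1)[C@H]23
F4 | step 12 | 4β,6β-O-(di-tert-butylsilylene)-5αH,7αH-guai-1(10)-ene-4β,6β,8α-triol | CC1=C2CC[C@]3(C)O[Si](C(C)(C)C)(C(C)(C)C)O[C@H]([C@H](C(C)C)[C@@H](O)C1)[C@H]23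
F5 | step 12 | 8α-(4-acetoxybenzoyloxy)-4β,6β-O-(di-tert-butylsilylene)-5αH,7αH-guai-1(10)-ene-4β,6β-diol | CC1=C2CC[C@]3(C)O[Si](C(C)(C)C)(C(C)(C)C)O[C@H]([C@H](C(C)C)[C@@H](OC(=O)c4ccc(OC(C)=O)cc4)C1)[C@H]23
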